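The trans-fused oxepane (ring B: C4, O5, C6–C10) and methylenecyclohexane (ring A: C1–C4, C10, C11) are disconnected at O5–C6 and C10–C11. They unfold to a linear bis-epoxide (C6–C7 and C4–C10) ending in a trisubstituted allylsilane. One silyl-triflate-triggered cascade should close both rings, set C10 and C11, deliver the C7 carbinol and unveil the C1 methylene. It exploits the tertiary ether carbon C6, the methyl-bearing quaternary C10 and the C1 methylene beside C11. The precursor is the (4S,7S,10S)-bis-epoxy allylsilane carrying a C13 silyl ether. Rings C and D come from a sister enolsilane cascade and are joined at C13–C14 by aldol condensation.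

Key step: step 10

Numbering: the main chain runs from the methylene-bearing ring carbon C1 to the carbinol carbon C24, O5 and O20 are the ring oxygens, ring A is C1–C4/C10/C11, ring B is C4/O5/C6–C10, ring C is C14/C15/C21–C24, ring D is C15–C19/O20/C21; the target is 4S,7S,10S,11R,14S,15S,21S,24R.

Remark: the allylsilane double bond C1=C11 must have C2 and C12 trans; because the silylmethyl carbon outranks C2, this geometry is (Z) by the CIP rules.

Remark: the 7S carbinol requires S-configured epoxides, so the L-fructose-derived enantiomer of the Shi ketone is used.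

Remark: a C24 ketone flanked by C14H2 and C23H2 would enolise toward the less hindered C23, so ring C is first dehydrogenated to the C22=C23 enone, which leaves C14 as the only kinetically acidic position for the coupling.

Assumption: isomerically pure (E)-geranylacetone and the L-fructose-derived Shi ketone (1,2:4,5-di-O-isopropylidene-β-L-erythro-2,3-hexodiulo-2,6-pyranose, otherwise made from L-sorbose) are purchased.

Abbreviations: TBDPS = tert-butyldiphenylsilyl, TBS = tert-butyldimethylsilyl, TES = triethylsilyl, DTBMP = 2,6-di-tert-butyl-4-methylpyridine.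

Step 1
Reactants: 1 geranyl bromide; 2 methyl acetoacetate
Product: 4 methyl (6E)-7,11-dimethyl-3-oxododeca-6,10-dienoate, via methyl acetoacetate dianion 3 (not isolated)
Conditions: NaH, THF, 0 °C; n-BuLi, 0 °C; then 1, 0 °C to rt; aq. HCl work-up
Reagents that add atoms: none
Why: γ-Alkylation of the acetoacetate dianion, whose terminal carbanion displaces the primary allylic bromide by SN2 without touching the (E)-alkene, forms C2–C3 and creates no stereocentre.

Step 2
Reactants: 4 methyl (6E)-7,11-dimethyl-3-oxododeca-6,10-dienoate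
Product: 6 methyl (2Z,6E)-3-[(diethoxyphosphoryl)oxy]-7,11-dimethyldodeca-2,6,10-trienoate, via sodium enolate of the keto ester 5 (not isolated)
Conditions: NaH, Et2O, 0 °C; then (EtO)2P(O)Cl, 0 °C to rt
Reagents that add atoms: diethyl chlorophosphate, CCOP(=O)(Cl)OCC
Why: O-Phosphorylation of the sodium-chelated enolate of the β-keto ester should give the (Z)-enol phosphate, which fixes the later C1=C11 geometry.

Step 3
Reactants: 6 methyl (2Z,6E)-3-[(diethoxyphosphoryl)oxy]-7,11-dimethyldodeca-2,6,10-trienoate; 7 (trimethylsilyl)methylmagnesium chloride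
Product: 8 methyl (2Z,6E)-7,11-dimethyl-3-[(trimethylsilyl)methyl]dodeca-2,6,10-trienoate
Conditions: Ni(acac)2 (5 mol %), THF, 0 °C to rt
Reagents that add atoms: none
Why: Nickel-catalysed Kumada-type coupling of an enol phosphate proceeds with retention of alkene geometry, so the silylmethyl group should end cis to the ester and C2 trans to C12.

Step 4
Reactants: 8 methyl (2Z,6E)-7,11-dimethyl-3-[(trimethylsilyl)methyl]dodeca-2,6,10-trienoate
Product: 9 methyl (2Z)-5-[(2S,3S)-3-{2-[(2S)-3,3-dimethyloxiran-2-yl]ethyl}-3-methyloxiran-2-yl]-3-[(trimethylsilyl)methyl]pent-2-enoate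
Conditions: L-fructose-derived Shi ketone (0.3 equiv per alkene), Oxone (2KHSO5·KHSO4·K2SO4), K2CO3, Bu4NHSO4, MeCN/dimethoxymethane/aq. Na2B4O7 buffer (pH about 10.5), 0 °C
Reagents that add atoms: Oxone (active component potassium peroxymonosulfate), [K+].[O-]S(=O)(=O)OO
Why: Shi asymmetric epoxidation by the chiral dioxirane attacks only the two electron-rich trisubstituted alkenes, the enoate alkene being deactivated, and the spiro transition state of the L-series ketone should deliver oxygen to the faces that give 7S and 4S,10S.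

Step 5
Reactants: 9 bis-epoxy enoate
Product: 10 (2Z)-5-[(2S,3S)-3-{2-[(2S)-3,3-dimethyloxiran-2-yl]ethyl}-3-methyloxiran-2-yl]-3-[(trimethylsilyl)methyl]pent-2-en-1-ol
Conditions: i-Bu2AlH (2.5 equiv), CH2Cl2, −78 °C; aq. KNaC4H4O6 work-up
Reagents that add atoms: none
Why: 1,2-Reduction of the conjugated ester by the aluminium hydride at low temperature should stop at the allylic alcohol and leave the trisubstituted epoxides and the allylsilane untouched.

Step 6
Reactants: 10 allylic alcohol
Product: 11 (2Z)-5-[(2S,3S)-3-{2-[(2S)-3,3-dimethyloxiran-2-yl]ethyl}-3-methyloxiran-2-yl]-3-[(trimethylsilyl)methyl]pent-2-enal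
Conditions: MnO2 (activated, excess), CH2Cl2, rt
Reagents that add atoms: none
Why: Neutral heterogeneous allylic oxidation with MnO2 should give the enal without acid or base that could isomerise C1=C11 or open the epoxides.

Step 7
Reactants: 11 enal
Product: 12 bis-epoxy (Z)-diene (the C12 aldehyde of 11 converted into the C12=C13 vinyl group)
Conditions: Ph3PCH3Br, KN(SiMe3)2, THF, 0 °C; then 11, −78 to 0 °C
Reagents that add atoms: methyltriphenylphosphonium bromide, C[P+](c1ccccc1)(c1ccccc1)c1ccccc1.[Br-]
Why: Wittig methylenation by the non-stabilised ylide adds C13 by 1,2-attack on the aldehyde and should not alter the trisubstituted alkene geometry or the epoxides.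

Step 8
Reactants: 12 bis-epoxy (Z)-diene
Product: 14 (3Z)-6-[(2S,3S)-3-{2-[(2S)-3,3-dimethyloxiran-2-yl]ethyl}-3-methyloxiran-2-yl]-4-[(trimethylsilyl)methyl]hex-3-en-1-ol, via B-alkyl-9-borabicyclononane 13 (not isolated)
Conditions: 9-BBN (1.3 equiv), THF, 0 °C to rt; then 3 M NaOH, 30% H2O2, 0 °C
Reagents that add atoms: hydrogen peroxide, OO; 9-borabicyclo[3.3.1]nonane, B1C2CCCC1CCC2 (boron of intermediate 13 only)
Why: Anti-Markovnikov hydroboration–oxidation, in which the bulky borane should add only to the monosubstituted terminus of the 1,3-diene, places oxygen on C13.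

Step 9
Reactants: 14 homoallylic alcohol
Product: 15 tert-butyl{[(3Z)-6-[(2S,3S)-3-{2-[(2S)-3,3-dimethyloxiran-2-yl]ethyl}-3-methyloxiran-2-yl]-4-[(trimethylsilyl)methyl]hex-3-en-1-yl]oxy}diphenylsilane
Conditions: t-BuPh2SiCl, imidazole, DMF, rt
Reagents that add atoms: tert-butyldiphenylsilyl chloride, CC(C)(C)[Si](Cl)(c1ccccc1)c1ccccc1
Why: Standard silylation of the primary alcohol gives an ether that is inert to silyl triflate at low temperature and too remote and hindered to compete as a nucleophile in the cascade.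

Step 10
Reactants: 15 bis-epoxy allylsilane (4S,7S,10S; C2 trans to C12; C13–OTBDPS)
Product: 17 (3S,5aS,6R,9aS)-6-{2-[(tert-butyldiphenylsilyl)oxy]ethyl}-2,2,5a-trimethyl-7-methylidenedecahydro-1-benzoxepin-3-ol, via C7 trimethylsilyl ether 16 (not isolated)
Conditions: Me3SiOTf (1.1 equiv), DTBMP (1.5 equiv), CH2Cl2, −78 °C; then K2CO3, MeOH, 0 °C
Reagents that add atoms: trimethylsilyl trifluoromethanesulfonate, C[Si](C)(C)OS(=O)(=O)C(F)(F)F (silyl group of intermediate 16 only)
Why: Me3Si+ binds the oxygen of the C6–C7 epoxide, the oxygen of the C4–C10 epoxide (the future O5) attacks tertiary C6 to give a bicyclic epoxonium ion, and allylsilane carbon C11 opens this ion at tertiary C10 anti to the departing oxygen while the β-silyl cation at C1 loses Me3Si+ to leave the methylene; methanolysis of the C7 silyl ether then frees the carbinol. The closest known reaction type is the silyl-triflate-promoted endo-selective polyepoxide oxacyclization terminated by an allylsilane or enolsilane carbacyclization. Ring B closes by endo opening of the terminal epoxide at its more substituted carbon and is seven-membered once the C10–O5 bond has broken, and ring A closes by a six-membered chair carbacyclization in which both alkene carbons lie in the new ring. C10 is set by stereospecific inversion of the epoxide carbon, C11 by the chair transition state in which C12, trans to C2 on the alkene, becomes equatorial and cis to the C10 methyl, and C4 and C7 keep their epoxide-derived C–O bonds. The step needs attack at C6 rather than C7 and at C10 rather than C4, which the cation-stabilising methyl-bearing carbons secure, and carbon rather than proton capture at the allylsilane, which the hindered pyridine base and low temperature should secure.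

Step 11
Reactants: 17 bicyclic carbinol
Product: 18 C7 tert-butyldimethylsilyl ether of 17
Conditions: t-BuMe2SiOTf, 2,6-lutidine, CH2Cl2, −78 to 0 °C
Reagents that add atoms: tert-butyldimethylsilyl trifluoromethanesulfonate, CC(C)(C)[Si](C)(C)OS(=O)(=O)C(F)(F)F
Why: Silylation by the silyl triflate and a hindered base is the standard way to protect a neopentyl-type secondary alcohol, and no stereocentre is touched.

Step 12
Reactants: 18 bis-silyl ether
Product: 19 primary alcohol (C13–OH) carrying the C7 tert-butyldimethylsilyl ether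
Conditions: Bu4NF, AcOH (1:1), THF, 0 °C to rt
Reagents that add atoms: none
Why: Acetic-acid-buffered fluoride desilylation should cleave the unhindered primary diphenylsilyl ether, whose silicon is the more electrophilic toward fluoride, well before the neopentyl-type secondary silyl ether at C7.

Step 13
Reactants: 19 primary alcohol
Product: 20 C13 aldehyde carrying the C7 tert-butyldimethylsilyl ether
Conditions: Dess–Martin periodinane, NaHCO3, CH2Cl2, 0 °C to rt
Reagents that add atoms: none
Why: Buffered Dess–Martin oxidation should give the aldehyde without over-oxidation and without acid that could move the C1 methylene.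

Step 14
Reactants: 21 (E)-geranylacetone
Product: 22 4-[(2S,3S)-3-{2-[(2S)-3,3-dimethyloxiran-2-yl]ethyl}-3-methyloxiran-2-yl]butan-2-one
Conditions: L-fructose-derived Shi ketone (0.3 equiv per alkene), Oxone (2KHSO5·KHSO4·K2SO4), K2CO3, Bu4NHSO4, MeCN/dimethoxymethane/aq. Na2B4O7 buffer, 0 °C
Reagents that add atoms: Oxone (active component potassium peroxymonosulfate), [K+].[O-]S(=O)(=O)OO
Why: Shi asymmetric epoxidation, far faster through the activated chiral ketone than through the unactivated methyl ketone of the substrate, should set 18S and 15S,21S by the same facial sense as in step 4.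

Step 15
Reactants: 22 bis-epoxy ketone
Product: 24 triethylsilyl enol ether of 22 at the methyl terminus (C14=C24), via lithium enolate 23 (not isolated)
Conditions: LiN(i-Pr)2, THF, −78 °C (ketone added to base); then Et3SiCl, Et3N, −78 to 0 °C
Reagents that add atoms: chlorotriethylsilane, CC[Si](Cl)(CC)CC
Why: Kinetic deprotonation of a methyl ketone by the hindered amide occurs at the methyl group, and O-silylation at low temperature should trap the terminal enolate before it can equilibrate or open an epoxide.

Step 16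
Reactants: 24 bis-epoxy enol ether
Product: 25 (3S,5aS,9aS)-2,2,5a-trimethyl-3-[(triethylsilyl)oxy]perhydro-1-benzoxepin-7-one
Conditions: Et3SiOTf (1.1 equiv), DTBMP (1.5 equiv), CH2Cl2, −78 °C; aq. NaHCO3 quench
Reagents that add atoms: triethylsilyl trifluoromethanesulfonate, CC[Si](CC)(CC)OS(=O)(=O)C(F)(F)F (its silyl group ends on O18, that of 24 is released in turn)
Why: Silyl-triflate-promoted polyepoxide oxa- and carbacyclization terminated by an enolsilane: the silyl cation stays on O18, O20 attacks tertiary C19, and enol carbon C14 opens the epoxonium ion at C15 with inversion through a chair, which should give the trans-fused bicycle with 15S and 21S and the C24 ketone.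

Step 17
Reactants: 25 bicyclic ketone
Product: 27 the 8,9-didehydro derivative of 25 (C22=C23 enone), via trimethylsilyl enol ether 26 (not isolated)
Conditions: LiN(i-Pr)2, Me3SiCl, THF, −78 °C; then Pd(OAc)2 (1.1 equiv), MeCN, rt
Reagents that add atoms: chlorotrimethylsilane, C[Si](C)(C)Cl (silyl group of intermediate 26 only)
Why: Saegusa–Ito oxidation: kinetic enolisation occurs at the less hindered C23, and only that enol ether can undergo β-hydride elimination because C15 is quaternary, so a single enone should form.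

Step 18
Reactants: 27 enone; 20 aldehyde
Product: 29 aldol adduct (C13 carbinol bonded to C14; mixture at C13 and C14), via lithium dienolate 28 (not isolated)
Conditions: LiN(i-Pr)2, THF, −78 °C; then 20, −78 °C; AcOH quench
Reagents that add atoms: none
Why: Kinetic α′-deprotonation of the cyclohexenone gives the cross-conjugated lithium dienolate, whose directed aldol addition should form the C13–C14 bond regiospecifically; the two new centres are erased in the next steps.

Step 19
Reactants: 29 aldol adduct
Product: 31 cross-conjugated dienone (C13=C14 and C22=C23 flanking the C24 ketone), via C13 mesylate 30 (not isolated)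
Conditions: MeSO2Cl, Et3N, CH2Cl2, 0 °C; then DBU, rt
Reagents that add atoms: methanesulfonyl chloride, CS(=O)(=O)Cl (mesyl group of intermediate 30 only)
Why: Mesylation of the β-hydroxy ketone followed by E1cB elimination should give the exocyclic enone, and either alkene geometry serves because the double bond is reduced next.

Step 20
Reactants: 31 dienone
Product: 32 saturated C24 ketone (4S,7S,10S,11R,14S,15S,18S,21S; C7–OTBS, C18–OTES)
Conditions: [(Ph3P)CuH]6, THF/PhMe, H2O (10 equiv), rt
Reagents that add atoms: none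
Why: Copper hydride conjugate reduction is selective for the two enone double bonds over the isolated C1 methylene and the ketone; C14 is set on protonation of the enolate, where axial delivery anti to the axial C15 methyl and the thermodynamic preference both place C13 equatorial, and the centre remains correctable by base equilibration.

Step 21
Reactants: 32 ketone
Product: 33 C24 tertiary alcohol (24R; C7–OTBS, C18–OTES)
Conditions: MeLi, CeCl3 (anhydrous), THF, −78 °C; aq. NH4Cl
Reagents that add atoms: methyllithium, [Li]C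
Why: Organocerium 1,2-addition suppresses enolisation of the hindered ketone, and the methyl group should enter along the equatorial trajectory because the axial face is blocked by the syn-axial C15 methyl, giving the axial hydroxyl and equatorial methyl at C24.

Step 22
Reactants: 33 tertiary alcohol
Product: 34 C18,C24-diol carrying the C7 tert-butyldimethylsilyl ether
Conditions: HF·pyridine, pyridine, THF, 0 °C
Reagents that add atoms: none
Why: Buffered fluoride desilylation should cleave the triethylsilyl ether much faster than the equally hindered tert-butyldimethylsilyl ether, so only O18 is freed.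

Step 23
Reactants: 34 diol
Product: 35 C18 ketone carrying the C7 tert-butyldimethylsilyl ether
Conditions: Dess–Martin periodinane, NaHCO3, CH2Cl2, rt
Reagents that add atoms: none
Why: Dess–Martin oxidation acts on the only free secondary alcohol, the tertiary C24 alcohol cannot be oxidised, and C19 is quaternary, so no stereocentre is at risk.

Step 24
Reactants: 35 silyl-protected ketone
Product: 36 target CNP0160418.1
Conditions: Bu4NF, THF, rt to 40 °C
Reagents that add atoms: none
Why: Fluoride-mediated cleavage of the last silyl ether frees the C7 carbinol under conditions that should leave the ketone, the tertiary alcohol and the methylene untouched.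

Compound list
1 | geranyl bromide | CC(C)=CCC/C(C)=C/CBr | starting material
2 | methyl acetoacetate | COC(=O)CC(C)=O | starting material
3 | methyl acetoacetate dianion (sodium lithium salt) | [Na+].[Li+].[CH2-]C(=O)[CH-]C(=O)OC | intermediate (not isolated)
4 | methyl (6E)-7,11-dimethyl-3-oxododeca-6,10-dienoate | CC(C)=CCC/C(C)=C/CCC(=O)CC(=O)OC | intermediate
5 | sodium (Z)-enolate of 4 | CC(C)=CCC/C(C)=C/CC/C([O-])=C/C(=O)OC.[Na+] | intermediate (not isolated)
6 | methyl (2Z,6E)-3-[(diethoxyphosphoryl)oxy]-7,11-dimethyldodeca-2,6,10-trienoate | CC(C)=CCC/C(C)=C/CC/C(OP(=O)(OCC)OCC)=C/C(=O)OC | intermediate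
7 | (trimethylsilyl)methylmagnesium chloride | C[Si](C)(C)C[Mg]Cl | starting material
8 | methyl (2Z,6E)-7,11-dimethyl-3-[(trimethylsilyl)methyl]dodeca-2,6,10-trienoate | CC(C)=CCC/C(C)=C/CC/C(C[Si](C)(C)C)=C/C(=O)OC | intermediate
9 | methyl (2Z)-5-[(2S,3S)-3-{2-[(2S)-3,3-dimethyloxiran-2-yl]ethyl}-3-methyloxiran-2-yl]-3-[(trimethylsilyl)methyl]pent-2-enoate | CC1(C)O[C@H]1CC[C@]2(C)O[C@H]2CC/C(C[Si](C)(C)C)=C/C(=O)OC | intermediate
10 | (2Z)-pent-2-en-1-ol corresponding to 9 (C12 alcohol) | CC1(C)O[C@H]1CC[C@]2(C)O[C@H]2CC/C(C[Si](C)(C)C)=C/CO | intermediate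
11 | (2Z)-pent-2-enal corresponding to 9 (C12 aldehyde) | CC1(C)O[C@H]1CC[C@]2(C)O[C@H]2CC/C(C[Si](C)(C)C)=C/C=O | intermediate
12 | bis-epoxy (Z)-diene (C12=C13 vinyl on C11) | CC1(C)O[C@H]1CC[C@]2(C)O[C@H]2CC/C(C[Si](C)(C)C)=C/C=C | intermediate
13 | B-alkyl-9-borabicyclo[3.3.1]nonane (boron on C13) | CC1(C)O[C@H]1CC[C@]2(C)O[C@H]2CC/C(C[Si](C)(C)C)=C/CCB3C4CCCC3CCC4 | intermediate (not isolated)
14 | (3Z)-6-[(2S,3S)-3-{2-[(2S)-3,3-dimethyloxiran-2-yl]ethyl}-3-methyloxiran-2-yl]-4-[(trimethylsilyl)methyl]hex-3-en-1-ol | CC1(C)O[C@H]1CC[C@]2(C)O[C@H]2CC/C(C[Si](C)(C)C)=C/CCO | intermediate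
15 | tert-butyldiphenylsilyl ether of 14 (bis-epoxy allylsilane, 4S,7S,10S) | CC1(C)O[C@H]1CC[C@]2(C)O[C@H]2CC/C(C[Si](C)(C)C)=C/CCO[Si](c1ccccc1)(c1ccccc1)C(C)(C)C | intermediate
16 | C7 trimethylsilyl ether of 17 | C=C1CC[C@@H]2OC(C)(C)[C@@H](O[Si](C)(C)C)CC[C@@]2(C)[C@@H]1CCO[Si](c1ccccc1)(c1ccccc1)C(C)(C)C | intermediate (not isolated)
17 | (3S,5aS,6R,9aS)-6-{2-[(tert-butyldiphenylsilyl)oxy]ethyl}-2,2,5a-trimethyl-7-methylidenedecahydro-1-benzoxepin-3-ol (4S,7S,10S,11R) | C=C1CC[C@@H]2OC(C)(C)[C@@H](O)CC[C@@]2(C)[C@@H]1CCO[Si](c1ccccc1)(c1ccccc1)C(C)(C)C | intermediate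
18 | C7 tert-butyldimethylsilyl ether of 17 | C=C1CC[C@@H]2OC(C)(C)[C@@H](O[Si](C)(C)C(C)(C)C)CC[C@@]2(C)[C@@H]1CCO[Si](c1ccccc1)(c1ccccc1)C(C)(C)C | intermediate
19 | C13 primary alcohol, C7–OTBS | C=C1CC[C@@H]2OC(C)(C)[C@@H](O[Si](C)(C)C(C)(C)C)CC[C@@]2(C)[C@@H]1CCO | intermediate
20 | C13 aldehyde, C7–OTBS | C=C1CC[C@@H]2OC(C)(C)[C@@H](O[Si](C)(C)C(C)(C)C)CC[C@@]2(C)[C@@H]1CC=O | intermediate
21 | (E)-geranylacetone, (5E)-6,10-dimethylundeca-5,9-dien-2-one | CC(C)=CCC/C(C)=C/CCC(C)=O | starting material
22 | 4-[(2S,3S)-3-{2-[(2S)-3,3-dimethyloxiran-2-yl]ethyl}-3-methyloxiran-2-yl]butan-2-one (15S,18S,21S) | CC1(C)O[C@H]1CC[C@]2(C)O[C@H]2CCC(C)=O | intermediate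
23 | lithium enolate of 22 (C14=C24) | CC1(C)O[C@H]1CC[C@]2(C)O[C@H]2CCC(=C)[O-].[Li+] | intermediate (not isolated)
24 | triethylsilyl enol ether of 22 (C14=C24) | CC1(C)O[C@H]1CC[C@]2(C)O[C@H]2CCC(=C)O[Si](CC)(CC)CC | intermediate
25 | (3S,5aS,9aS)-2,2,5a-trimethyl-3-[(triethylsilyl)oxy]perhydro-1-benzoxepin-7-one (15S,18S,21S) | O=C1C[C@]2(C)CC[C@H](O[Si](CC)(CC)CC)C(C)(C)O[C@H]2CC1 | intermediate
26 | trimethylsilyl enol ether of 25 (C23=C24) | C[Si](C)(C)OC1C[C@]2(C)CC[C@H](O[Si](CC)(CC)CC)C(C)(C)O[C@H]2CC=1 | intermediate (not isolated)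
27 | 8,9-didehydro derivative of 25 (C22=C23 enone) | O=C1C[C@]2(C)CC[C@H](O[Si](CC)(CC)CC)C(C)(C)O[C@H]2C=C1 | intermediate
28 | lithium dienolate of 27 (C14=C24) | [Li+].[O-]C1=C[C@]2(C)CC[C@H](O[Si](CC)(CC)CC)C(C)(C)O[C@H]2C=C1 | intermediate (not isolated)
29 | aldol adduct (C13–OH, C13–C14 bond) | C=C1CC[C@@H]2OC(C)(C)[C@@H](O[Si](C)(C)C(C)(C)C)CC[C@@]2(C)[C@@H]1CC(O)C1[C@]2(C)CC[C@H](O[Si](CC)(CC)CC)C(C)(C)O[C@H]2C=CC1=O | intermediate
30 | C13 mesylate of 29 | C=C1CC[C@@H]2OC(C)(C)[C@@H](O[Si](C)(C)C(C)(C)C)CC[C@@]2(C)[C@@H]1CC(OS(C)(=O)=O)C1[C@]2(C)CC[C@H](O[Si](CC)(CC)CC)C(C)(C)O[C@H]2C=CC1=O | intermediate (not isolated)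
31 | cross-conjugated dienone (C13=C14, C22=C23) | C=C1CC[C@@H]2OC(C)(C)[C@@H](O[Si](C)(C)C(C)(C)C)CC[C@@]2(C)[C@@H]1CC=C1[C@]2(C)CC[C@H](O[Si](CC)(CC)CC)C(C)(C)O[C@H]2C=CC1=O | intermediate
32 | saturated C24 ketone (14S), C7–OTBS, C18–OTES | C=C1CC[C@@H]2OC(C)(C)[C@@H](O[Si](C)(C)C(C)(C)C)CC[C@@]2(C)[C@@H]1CC[C@H]1[C@]2(C)CC[C@H](O[Si](CC)(CC)CC)C(C)(C)O[C@H]2CCC1=O | intermediate
33 | C24 tertiary alcohol (24R), C7–OTBS, C18–OTES | C=C1CC[C@@H]2OC(C)(C)[C@@H](O[Si](C)(C)C(C)(C)C)CC[C@@]2(C)[C@@H]1CC[C@H]1[C@]2(C)CC[C@H](O[Si](CC)(CC)CC)C(C)(C)O[C@H]2CC[C@@]1(C)O | intermediate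
34 | C18,C24-diol, C7–OTBS | C=C1CC[C@@H]2OC(C)(C)[C@@H](O[Si](C)(C)C(C)(C)C)CC[C@@]2(C)[C@@H]1CC[C@H]1[C@]2(C)CC[C@H](O)C(C)(C)O[C@H]2CC[C@@]1(C)O | intermediate
35 | C18 ketone, C7–OTBS | C=C1CC[C@@H]2OC(C)(C)[C@@H](O[Si](C)(C)C(C)(C)C)CC[C@@]2(C)[C@@H]1CC[C@H]1[C@]2(C)CCC(=O)C(C)(C)O[C@H]2CC[C@@]1(C)O | intermediate
36 | CNP0160418.1 (4S,7S,10S,11R,14S,15S,21S,24R) | C=C1CC[C@@H]2OC(C)(C)[C@@H](O)CC[C@@]2(C)[C@@H]1CC[C@H]1[C@]2(C)CCC(=O)C(C)(C)O[C@H]2CC[C@@]1(C)O | target

Total step count: 24. Longest linear sequence: 20 steps (steps 1–13, then 18–24); the ring C/D branch (steps 14–17) joins at step 18.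

Steps most likely to fail

Step 10. The allylsilane may be lost by protodesilylation before ring A closes, the first epoxide may open in the exo sense, or the cascade may stall after one ring. Fallback: the bicycle is built by the enolsilane-terminated cascade that already serves rings C and D, and the side chain is added afterwards. It sets out from enone 27, whose ring system and configuration are those of rings A and B (C24, C14, C15, C21, O20, C19 and C18 correspond to C1, C11, C10, C4, O5, C6 and C7). Lithium dienolate 28 is added to (tert-butyldiphenylsilyloxy)acetaldehyde to give the aldol adduct F1, which is dehydrated through the mesylate F2 (MeSO2Cl, Et3N; DBU) to the dienone F3. Conjugate reduction of both enone double bonds with [(Ph3P)CuH]6 should give the ketone F4 with the side chain equatorial, and Wittig methylenation (Ph3P=CH2) gives the methylene compound F5. HF·pyridine then cleaves the triethylsilyl ether, and the route is rejoined at 17.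

Step 16. The enol ether may be hydrolysed to the methyl ketone before carbon–carbon bond formation, the cascade may stop after the oxacyclization, or the silyl group may be scrambled. Fallback: an allylsilane-terminated cascade followed by oxidative cleavage. From 22 the kinetic enol triflate F6 (LiN(i-Pr)2; PhNTf2) is coupled with 7 under Pd(PPh3)4 catalysis to the allylsilane F7. Me3SiOTf and DTBMP should give the methylene bicycle as its trimethylsilyl ether F8, carbonate methanolysis gives the alcohol F9, and Et3SiCl with imidazole gives the triethylsilyl ether F10. Ozonolysis (O3; Me2S) of the exocyclic methylene rejoins the route at 25.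

Step 18. Proton transfer between the hindered dienolate and the enolisable aldehyde, or retro-aldol cleavage during dehydration, may erode the coupling. Fallback: direct alkylation in place of aldol condensation. Alcohol 19 is converted (I2, PPh3, imidazole) into the primary iodide F11, which alkylates dienolate 28 (THF/DMPU, −78 to 0 °C) at C14 to give the alkylated enone F12. Conjugate reduction of the remaining C22=C23 double bond with [(Ph3P)CuH]6 and base equilibration at C14 (NaOMe, MeOH) rejoin the route at 32.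

Further compounds
F1 | step 10 | aldol adduct of 28 and (tert-butyldiphenylsilyloxy)acetaldehyde | O=C1C(C(O)CO[Si](c3ccccc3)(c3ccccc3)C(C)(C)C)[C@]2(C)CC[C@H](O[Si](CC)(CC)CC)C(C)(C)O[C@H]2C=C1
F2 | step 10 | mesylate of F1 | O=C1C(C(OS(C)(=O)=O)CO[Si](c3ccccc3)(c3ccccc3)C(C)(C)C)[C@]2(C)CC[C@H](O[Si](CC)(CC)CC)C(C)(C)O[C@H]2C=C1
F3 | step 10 | cross-conjugated dienone carrying the silyloxyethylidene group | O=C1C(=CCO[Si](c3ccccc3)(c3ccccc3)C(C)(C)C)[C@]2(C)CC[C@H](O[Si](CC)(CC)CC)C(C)(C)O[C@H]2C=C1
F4 | step 10 | C1 ketone of rings A and B, C7–OTES, C13–OTBDPS | CC(C)(C)[Si](c1ccccc1)(c1ccccc1)OCC[C@H]1[C@]2(C)CC[C@H](O[Si](CC)(CC)CC)C(C)(C)O[C@H]2CCC1=O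
F5 | step 10 | C7 triethylsilyl ether of 17 | CC(C)(C)[Si](c1ccccc1)(c1ccccc1)OCC[C@H]1[C@]2(C)CC[C@H](O[Si](CC)(CC)CC)C(C)(C)O[C@H]2CCC1=C
F6 | step 16 | kinetic enol triflate of 22 | CC1(C)O[C@H]1CC[C@]2(C)O[C@H]2CCC(=C)OS(=O)(=O)C(F)(F)F
F7 | step 16 | bis-epoxy 2-substituted allylsilane | CC1(C)O[C@H]1CC[C@]2(C)O[C@H]2CCC(=C)C[Si](C)(C)C
F8 | step 16 | C18 trimethylsilyl ether of the C24-methylene bicycle | C=C1C[C@]2(C)CC[C@H](O[Si](C)(C)C)C(C)(C)O[C@H]2CC1
F9 | step 16 | C24-methylene bicycle with free C18 alcohol | C=C1C[C@]2(C)CC[C@H](O)C(C)(C)O[C@H]2CC1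
F10 | step 16 | C18 triethylsilyl ether of F9 | C=C1C[C@]2(C)CC[C@H](O[Si](CC)(CC)CC)C(C)(C)O[C@H]2CC1
F11 | step 18 | C13 primary iodide, C7–OTBS | C=C1CC[C@@H]2OC(C)(C)[C@@H](O[Si](C)(C)C(C)(C)C)CC[C@@]2(C)[C@@H]1CCI
F12 | step 18 | C14-alkylated enone (C22=C23 retained) | C=C1CC[C@@H]2OC(C)(C)[C@@H](O[Si](C)(C)C(C)(C)C)CC[C@@]2(C)[C@@H]1CCC1[C@]2(C)CC[C@H](O[Si](CC)(CC)CC)C(C)(C)O[C@H]2C=CC1=O
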